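**Time of reading.** The flask is read at 3.0 min, and that time says little until it is counted in lifetimes of J.

| flask | X | D | remark | time |
|---|---|---|---|---|
| alder | 6.7 mM | 2.5 equiv | run made earlier |  |
| oak | 15 mM | 2.5 equiv | run made earlier |  |
| larch | 10 mM | 1.2 equiv | run made earlier |  |
| flask | 10 mM | 2.50 equiv |  | 3.0 min |

- alder (time / s: J / %, Q / %): 10.0: 1.8, 0; 15.0: 4.3, 0; 25.0: 4.0, 0; 40.0: 6.0, 0; 60.0: 7.6, 0.6; 120: 7.4, 0.7
- oak (time / s: J / %, Q / %): 10.0: 2.9, 0; 15.0: 1.7, 0.3; 25.0: 3.6, 1.2; 40.0: 4.8, 0; 60.0: 5.0, 1.2; 120: 4.1, 0
- larch (time / s: J / %, Q / %): 20.0: 3.8, 0.6; 40.0: 7.3, 2.4; 60.0: 9.7, 1.7; 80.0: 8.9, 0; 120: 10.6, 0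

(scatter of a reading: 1 percentage point)

1. the J and Q together standing at 3.0 min, as a percentage of the X charged
2. concentration of J in solution at 3.0 min, in percent of saturation

- J is meant together with its Q
- solid, in amounts per volume of the solution: Q
- the earlier runs were read with a standard deviation of 1 percentage point

**Two flasks.** Larch has the same c_X as the flask but 1.2 equiv of D against 2.50 equiv. Early in larch, the readings put J at 3.8% after 20.0 s, a making rate, as read, of 0.00190 s⁻¹ as a fraction of the X charged. The last J readings fall as c_D rises: larch 10.6%, alder 7.4%, oak 4.1%. This reckoning therefore reads J as a leaking tank: a first-order lag with D in excess (pseudo-first-order loss), its lifetime τ inverse to c_D, and standing J equal to making rate times τ.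

**Turnover count.** Larch's last reading, taken as standing J, gives an estimated τ = 55.8 s, and scaling by charged c_D gives 26.8 s for the flask, shorter. The turnover count, reading time over τ, is 6.72 for the flask and 2.15 for larch at its last reading. On this count, the flask should stand near 5.09%, lower than the last larch reading. That is c_J = 0.509 mM, below the 1.06 mM that larch held with a Q reading of 0%, so no crystals are expected.

**Forecast.** The forecast says 6.4% and 50%, on this ground: “The yield falls with increasing concentration”.

**Result.** The flask gives 5.92%, at 17.9% of saturation, against the 5.09% reckoned here.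

    X + D → E (k = 0.230 M⁻¹ s⁻¹)
    X → J (k = 0.00190 s⁻¹)
    D + E ⇌ G (K = 19.0 M⁻¹, k = 0.150 M⁻¹ s⁻¹)
    Q ⇌ J, rate k4*(cs4 - [J]) while solid is left; crystals form when [J] > cs4 (solubility = 3.30 mM, k = 0.0950 s⁻¹)
    D + J → Z (k = 0.680 M⁻¹ s⁻¹)

**The drain.** The step D + J → Z has the largest single effect on this yield: the flask without it stands at 19.3% instead of 5.92%. In the flask, J made over J standing thus counts 3.26 turnovers, fewer than the 6.72 reckoned. A neighbouring flask, the same recipe at 40 mM of X, scales the reckoned count by charged c_D to 26.9, and there J and Q stand at 0.470% after 3.0 min.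

(The earlier runs and the new flask stem from a simulated flask with made-up constants; the scatter is artificial.)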